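**Retrosynthetic overview**
1. The target joins C3 of ring C of unit 1 (the 4'-O-methyl flavone) to C6 of ring A of unit 2 (the apigenin unit). Unit 1 is therefore a 2,3-diaryl chromone whose C3 aryl is the phloroglucinol ring of unit 2 and whose C2 aryl is the 4-methoxyphenyl ring; the plan rests on this feature.
2. Last disconnection: ring C of unit 2 (its O1–C2 and C2–C3 bonds) goes back to a 2'-hydroxychalcone. This comes from 4-(benzyloxy)benzaldehyde and an acetyl group ortho to the one oxygen of that ring lying para to the biaryl bond (kept as an allyl ether; the two ortho oxygens are benzyl ethers).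
3. Key disconnection: ring C of unit 1 at C2–C3 and O1–C2, back to 2-hydroxydeoxybenzoin 9 and 4-methoxybenzoyl chloride 10 (aroyl shift to the methylene carbon, then cyclodehydration).
4. 9 comes from Hoesch acylation of phloroglucinol by arylacetonitrile 5, followed by 4,6-di-O-benzylation; 5 comes from 2,4,6-trihydroxybenzaldehyde by 4-O-allylation, 2,6-di-O-benzylation and one-carbon homologation.
5. Ring order: ring C of unit 1 (step 6), then ring C of unit 2 (step 10); all benzyl ethers are removed in the last step.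

Key step: step 6

Assumption: the target SMILES has no stereodescriptor, so the hindered C3–C6 biaryl axis between the units is left undefined (racemic if rotation proves slow); no stereocentre has to be set.

Step 1
Reactants: 1 2,4,6-trihydroxybenzaldehyde
Product: 2 4-(allyloxy)-2,6-dihydroxybenzaldehyde
Conditions: allyl bromide (1.0 equiv), K2CO3 (1.0 equiv), DMF, 0 °C → rt
Reagents that add atoms: allyl bromide, C=CCBr
Why: Williamson etherification; the 4-hydroxyl is the only one not hydrogen-bonded to the formyl group and is the most acidic, so one equivalent of base and halide should alkylate it first.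

Step 2
Reactants: 2 4-(allyloxy)-2,6-dihydroxybenzaldehyde
Product: 3 4-(allyloxy)-2,6-bis(benzyloxy)benzaldehyde
Conditions: BnBr (2.5 equiv), K2CO3 (3 equiv), DMF, 60 °C
Reagents that add atoms: benzyl bromide, BrCc1ccccc1
Why: Williamson etherification under more forcing conditions should alkylate both chelated ortho hydroxyls, while the allyl ether is inert far below Claisen rearrangement temperatures.

Step 3
Reactants: 3 4-(allyloxy)-2,6-bis(benzyloxy)benzaldehyde
Product: 5 2-[4-(allyloxy)-2,6-bis(benzyloxy)phenyl]acetonitrile, via N-(1-tosylalkenyl)formamide 4 (not isolated)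
Conditions: TosMIC, t-BuOK, DME, −40 °C; then MeOH, reflux
Reagents that add atoms: TosMIC (p-toluenesulfonylmethyl isocyanide), Cc1ccc(cc1)S(=O)(=O)C[N+]#[C-]
Why: van Leusen reductive cyanation, in which the TosMIC anion adds to the aldehyde, the oxazoline opens to formamide 4, and methanolysis with loss of sulfinate gives the homologous nitrile; no acid is used, so every ether should survive.

Step 4
Reactants: 5 2-[4-(allyloxy)-2,6-bis(benzyloxy)phenyl]acetonitrile; 6 phloroglucinol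
Product: 8 2-[4-(allyloxy)-2,6-bis(benzyloxy)phenyl]-1-(2,4,6-trihydroxyphenyl)ethanone, via ketiminium chloride 7 (not isolated)
Conditions: ZnCl2, HCl (g), Et2O, 0 °C; then H2O/THF, 70 °C
Reagents that add atoms: water, O
Why: Houben–Hoesch acylation, in which the HCl/ZnCl2-activated nitrile is attacked by phloroglucinol (far more nucleophilic than the trialkoxy ring of 5, and symmetric, so only one ketimine can form) and hydrolysis of 7 gives the aryl ketone.

Step 5
Reactants: 8 2-[4-(allyloxy)-2,6-bis(benzyloxy)phenyl]-1-(2,4,6-trihydroxyphenyl)ethanone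
Product: 9 2-[4-(allyloxy)-2,6-bis(benzyloxy)phenyl]-1-[2,4-bis(benzyloxy)-6-hydroxyphenyl]ethanone
Conditions: BnBr (2.1 equiv), K2CO3, DMF, rt
Reagents that add atoms: benzyl bromide, BrCc1ccccc1
Why: Williamson etherification of the para hydroxyl and one ortho hydroxyl, as in the known 4,6-di-O-benzylation of phloroacetophenone; the last ortho hydroxyl is held in a hydrogen bond to the ketone and should stay free under these mild conditions.

Step 6
Reactants: 9 2-[4-(allyloxy)-2,6-bis(benzyloxy)phenyl]-1-[2,4-bis(benzyloxy)-6-hydroxyphenyl]ethanone; 10 4-methoxybenzoyl chloride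
Product: 13 3-[4-(allyloxy)-2,6-bis(benzyloxy)phenyl]-5,7-bis(benzyloxy)-2-(4-methoxyphenyl)-4H-chromen-4-one, via aryl 4-methoxybenzoate 11 (not isolated), via 2-aryl-1,3-diketone 12 (not isolated)
Conditions: 10 (1.2 equiv), DBU (3 equiv), pyridine, 0 → 80 °C; then AcOH, 100 °C
Reagents that add atoms: none
Why: Baker–Venkataraman rearrangement followed by cyclodehydration, the known route from 2-hydroxydeoxybenzoins to 2,3-diaryl chromones. The chelated phenol is first esterified to 11; DBU then forms the enolate of the doubly activated benzylic methylene, which attacks the ester carbonyl through a six-membered cyclic transition state and collapses to the phenoxide of 12 (O-to-C 1,5-acyl shift, new C2–C3 bond). On acidification the phenol adds to the anisoyl ketone (6-exo-trig) and the hemiketal loses water, forming O1–C2 and closing ring C of unit 1. No stereocentre results because C2 and C3 both become sp2. The step needs C-acylation rather than O-acylation of the enolate, and chromone closure rather than retro-Claisen cleavage or closure through another oxygen. Intramolecular delivery enforces C-acylation, an anhydrous non-nucleophilic base avoids deacylation, and because both ortho oxygens of the unit 2 ring are benzyl ethers the ring A phenol is the only hydroxyl able to cyclise, so no benzofuran can form.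

Step 7
Reactants: 13 3-[4-(allyloxy)-2,6-bis(benzyloxy)phenyl]-5,7-bis(benzyloxy)-2-(4-methoxyphenyl)-4H-chromen-4-one
Product: 14 3-[3-acetyl-4-(allyloxy)-2,6-bis(benzyloxy)phenyl]-5,7-bis(benzyloxy)-2-(4-methoxyphenyl)-4H-chromen-4-one
Conditions: AcOH, (CF3CO)2O, CH2Cl2, 0 °C → rt
Reagents that add atoms: acetic acid, CC(=O)O
Why: Friedel–Crafts acylation by acetyl trifluoroacetate formed in the flask; the trialkoxy ring of unit 2 is the only ring not deactivated by a conjugated carbonyl and its two free positions are equivalent, so a single acetophenone should form with the acetyl group ortho to the allyloxy oxygen, and no Lewis acid strong enough to cleave benzyl ethers is present.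

Step 8
Reactants: 14 3-[3-acetyl-4-(allyloxy)-2,6-bis(benzyloxy)phenyl]-5,7-bis(benzyloxy)-2-(4-methoxyphenyl)-4H-chromen-4-one
Product: 15 3-[3-acetyl-2,6-bis(benzyloxy)-4-hydroxyphenyl]-5,7-bis(benzyloxy)-2-(4-methoxyphenyl)-4H-chromen-4-one
Conditions: Pd(PPh3)4 (5 mol%), morpholine, THF, rt
Reagents that add atoms: none
Why: Tsuji–Trost deallylation, in which zerovalent palladium ionises the allyl aryl ether and morpholine traps the allyl fragment; benzyl ethers, the methyl ether and both ketones are inert, and only the oxygen para to the biaryl bond is freed.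

Step 9
Reactants: 15 3-[3-acetyl-2,6-bis(benzyloxy)-4-hydroxyphenyl]-5,7-bis(benzyloxy)-2-(4-methoxyphenyl)-4H-chromen-4-one; 16 4-(benzyloxy)benzaldehyde
Product: 17 5,7-bis(benzyloxy)-3-{2,6-bis(benzyloxy)-3-[(E)-3-(4-benzyloxyphenyl)prop-2-enoyl]-4-hydroxyphenyl}-2-(4-methoxyphenyl)-4H-chromen-4-one
Conditions: KOH (50% aq.), EtOH/THF, rt
Reagents that add atoms: none
Why: Claisen–Schmidt condensation, in which the methyl ketone enolate adds to the non-enolisable aldehyde and E1cB dehydration gives the thermodynamically favoured E-chalcone; the fully substituted chromone of unit 1 has no acidic C–H and should resist ethanolic hydroxide at room temperature.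

Step 10
Reactants: 17 5,7-bis(benzyloxy)-3-{2,6-bis(benzyloxy)-3-[(E)-3-(4-benzyloxyphenyl)prop-2-enoyl]-4-hydroxyphenyl}-2-(4-methoxyphenyl)-4H-chromen-4-one
Product: 19 6-[5,7-bis(benzyloxy)-2-(4-methoxyphenyl)-4-oxo-4H-chromen-3-yl]-5,7-bis(benzyloxy)-2-[4-(benzyloxy)phenyl]-4H-chromen-4-one, via flavanone 18 (not isolated)
Conditions: I2 (10 mol%), DMSO, 130 °C
Reagents that add atoms: none
Why: Oxidative cyclisation of a 2'-hydroxychalcone with I2/DMSO, in which 6-endo-trig oxa-Michael addition of the only free hydroxyl gives flavanone 18 and iodination–elimination introduces the double bond while DMSO reoxidises HI; the other oxygen ortho to the enone is a benzyl ether, so only the 6-linked flavone can form.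

Step 11
Reactants: 19 6-[5,7-bis(benzyloxy)-2-(4-methoxyphenyl)-4-oxo-4H-chromen-3-yl]-5,7-bis(benzyloxy)-2-[4-(benzyloxy)phenyl]-4H-chromen-4-one
Product: 20 6-[5,7-dihydroxy-2-(4-methoxyphenyl)-4-oxo-4H-chromen-3-yl]-5,7-dihydroxy-2-(4-hydroxyphenyl)-4H-chromen-4-one (CNP0273516.0)
Conditions: H2 (1 atm), Pd/C (10%), THF/MeOH, rt
Reagents that add atoms: none
Why: Catalytic hydrogenolysis should cleave all five benzyl aryl ethers, while the aryl methyl ether and the conjugated chromone double bonds are not expected to react under these conditions.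

**Compound list**
1 | 2,4,6-trihydroxybenzaldehyde | O=Cc1c(O)cc(O)cc1O | starting material
2 | 4-(allyloxy)-2,6-dihydroxybenzaldehyde | O=Cc1c(O)cc(OCC=C)cc1O | intermediate
3 | 4-(allyloxy)-2,6-bis(benzyloxy)benzaldehyde | O=Cc1c(OCc2ccccc2)cc(OCC=C)cc1OCc1ccccc1 | intermediate
4 | N-{2-[4-(allyloxy)-2,6-bis(benzyloxy)phenyl]-1-tosylethenyl}formamide | O=CNC(=Cc1c(OCc2ccccc2)cc(OCC=C)cc1OCc1ccccc1)S(=O)(=O)c1ccc(C)cc1 | intermediate
5 | 2-[4-(allyloxy)-2,6-bis(benzyloxy)phenyl]acetonitrile | N#CCc1c(OCc2ccccc2)cc(OCC=C)cc1OCc1ccccc1 | intermediate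
6 | phloroglucinol (benzene-1,3,5-triol) | Oc1cc(O)cc(O)c1 | starting material
7 | 2-[4-(allyloxy)-2,6-bis(benzyloxy)phenyl]-1-(2,4,6-trihydroxyphenyl)ethaniminium chloride | [Cl-].[NH2+]=C(Cc1c(OCc2ccccc2)cc(OCC=C)cc1OCc1ccccc1)c1c(O)cc(O)cc1O | intermediate
8 | 2-[4-(allyloxy)-2,6-bis(benzyloxy)phenyl]-1-(2,4,6-trihydroxyphenyl)ethanone | O=C(Cc1c(OCc2ccccc2)cc(OCC=C)cc1OCc1ccccc1)c1c(O)cc(O)cc1O | intermediate
9 | 2-[4-(allyloxy)-2,6-bis(benzyloxy)phenyl]-1-[2,4-bis(benzyloxy)-6-hydroxyphenyl]ethanone | O=C(Cc1c(OCc2ccccc2)cc(OCC=C)cc1OCc1ccccc1)c1c(O)cc(OCc2ccccc2)cc1OCc1ccccc1 | intermediate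
10 | 4-methoxybenzoyl chloride | COc1ccc(C(=O)Cl)cc1 | starting material
11 | 2-{[4-(allyloxy)-2,6-bis(benzyloxy)phenyl]acetyl}-3,5-bis(benzyloxy)phenyl 4-methoxybenzoate | COc1ccc(C(=O)Oc2cc(OCc3ccccc3)cc(OCc3ccccc3)c2C(=O)Cc2c(OCc3ccccc3)cc(OCC=C)cc2OCc2ccccc2)cc1 | intermediate
12 | 2-[4-(allyloxy)-2,6-bis(benzyloxy)phenyl]-1-[2,4-bis(benzyloxy)-6-hydroxyphenyl]-3-(4-methoxyphenyl)propane-1,3-dione (racemic) | COc1ccc(C(=O)C(C(=O)c2c(O)cc(OCc3ccccc3)cc2OCc2ccccc2)c2c(OCc3ccccc3)cc(OCC=C)cc2OCc2ccccc2)cc1 | intermediate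
13 | 3-[4-(allyloxy)-2,6-bis(benzyloxy)phenyl]-5,7-bis(benzyloxy)-2-(4-methoxyphenyl)-4H-chromen-4-one | COc1ccc(-c2oc3cc(OCc4ccccc4)cc(OCc4ccccc4)c3c(=O)c2-c2c(OCc3ccccc3)cc(OCC=C)cc2OCc2ccccc2)cc1 | intermediate
14 | 3-[3-acetyl-4-(allyloxy)-2,6-bis(benzyloxy)phenyl]-5,7-bis(benzyloxy)-2-(4-methoxyphenyl)-4H-chromen-4-one | COc1ccc(-c2oc3cc(OCc4ccccc4)cc(OCc4ccccc4)c3c(=O)c2-c2c(OCc3ccccc3)cc(OCC=C)c(C(C)=O)c2OCc2ccccc2)cc1 | intermediate
15 | 3-[3-acetyl-2,6-bis(benzyloxy)-4-hydroxyphenyl]-5,7-bis(benzyloxy)-2-(4-methoxyphenyl)-4H-chromen-4-one | COc1ccc(-c2oc3cc(OCc4ccccc4)cc(OCc4ccccc4)c3c(=O)c2-c2c(OCc3ccccc3)cc(O)c(C(C)=O)c2OCc2ccccc2)cc1 | intermediate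
16 | 4-(benzyloxy)benzaldehyde | O=Cc1ccc(OCc2ccccc2)cc1 | starting material
17 | 5,7-bis(benzyloxy)-3-{2,6-bis(benzyloxy)-3-[(E)-3-(4-benzyloxyphenyl)prop-2-enoyl]-4-hydroxyphenyl}-2-(4-methoxyphenyl)-4H-chromen-4-one | COc1ccc(-c2oc3cc(OCc4ccccc4)cc(OCc4ccccc4)c3c(=O)c2-c2c(OCc3ccccc3)cc(O)c(C(=O)/C=C/c3ccc(OCc4ccccc4)cc3)c2OCc2ccccc2)cc1 | intermediate
18 | 6-[5,7-bis(benzyloxy)-2-(4-methoxyphenyl)-4-oxo-4H-chromen-3-yl]-5,7-bis(benzyloxy)-2-[4-(benzyloxy)phenyl]chroman-4-one (racemic) | COc1ccc(-c2oc3cc(OCc4ccccc4)cc(OCc4ccccc4)c3c(=O)c2-c2c(OCc3ccccc3)cc3OC(c4ccc(OCc5ccccc5)cc4)CC(=O)c3c2OCc2ccccc2)cc1 | intermediate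
19 | 6-[5,7-bis(benzyloxy)-2-(4-methoxyphenyl)-4-oxo-4H-chromen-3-yl]-5,7-bis(benzyloxy)-2-[4-(benzyloxy)phenyl]-4H-chromen-4-one | COc1ccc(-c2oc3cc(OCc4ccccc4)cc(OCc4ccccc4)c3c(=O)c2-c2c(OCc3ccccc3)cc3oc(-c4ccc(OCc5ccccc5)cc4)cc(=O)c3c2OCc2ccccc2)cc1 | intermediate
20 | 6-[5,7-dihydroxy-2-(4-methoxyphenyl)-4-oxo-4H-chromen-3-yl]-5,7-dihydroxy-2-(4-hydroxyphenyl)-4H-chromen-4-one (CNP0273516.0) | COc1ccc(-c2oc3cc(O)cc(O)c3c(=O)c2-c2c(O)cc3oc(-c4ccc(O)cc4)cc(=O)c3c2O)cc1 | target

**Totals**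
Total step count: 11. Longest linear sequence: 11 steps (1 → 20); 6, 10 and 16 are purchased.

**Steps most likely to fail**

Step 6. The enolate carbon is flanked by a 2,6-disubstituted aryl ring and may fail to take up the aroyl group; alternatively, retro-Claisen loss of an acyl group from 12 may outrun ring closure. The fallback sets out from 9 and returns at 13. 9 is condensed with 4-methoxybenzaldehyde (piperidine, EtOH, reflux); Knoevenagel condensation at the methylene followed by oxa-Michael closure through the ring A phenol should give trans-3-[4-(allyloxy)-2,6-bis(benzyloxy)phenyl]-5,7-bis(benzyloxy)-2-(4-methoxyphenyl)chroman-4-one F1 (racemic). Dehydrogenation with DDQ (dioxane, 100 °C) should then give 13. The same two bonds are made, but C2 arrives at the aldehyde oxidation level and no acyl transfer is needed.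

Step 4. Benzyl groups on the very electron-rich ring may be lost or migrate under HCl/ZnCl2, and the hindered nitrilium may be captured slowly. The fallback sets out from 5 and returns at 9, replacing electrophilic acylation by addition of an aryl nucleophile. DIBAL-H (toluene, −78 °C, then aqueous Rochelle salt) reduces 5 to 2-[4-(allyloxy)-2,6-bis(benzyloxy)phenyl]acetaldehyde F2. Separately, NBS (CH2Cl2, −78 → 0 °C) brominates purchased 1,3,5-tris(benzyloxy)benzene to 2-bromo-1,3,5-tris(benzyloxy)benzene F3, and n-BuLi (THF, −78 °C) converts it into [2,4,6-tris(benzyloxy)phenyl]lithium F4. Addition of F2 at −78 °C should give 2-[4-(allyloxy)-2,6-bis(benzyloxy)phenyl]-1-[2,4,6-tris(benzyloxy)phenyl]ethanol F5 (racemic). Dess–Martin periodinane (NaHCO3, CH2Cl2) oxidises it to 2-[4-(allyloxy)-2,6-bis(benzyloxy)phenyl]-1-[2,4,6-tris(benzyloxy)phenyl]ethanone F6. MgBr2·OEt2 (toluene/Et2O, 80 °C) then cleaves one benzyl ether ortho to the carbonyl through a magnesium chelate and gives 9.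

Step 7. The acyl cation may attack a wrong site (ring A of unit 1 or the allyl alkene), or trifluoroacetic acid may strip a benzyl group from the activated ring. The fallback sets out from 13 and returns at 15, installing the acetyl group by cross-coupling. Pd(PPh3)4/morpholine (THF, rt) removes the allyl group to give 3-[2,6-bis(benzyloxy)-4-hydroxyphenyl]-5,7-bis(benzyloxy)-2-(4-methoxyphenyl)-4H-chromen-4-one F7. NIS (1.0 equiv, CH2Cl2, −20 °C) iodinates ortho to the free hydroxyl to give 3-[2,6-bis(benzyloxy)-4-hydroxy-3-iodophenyl]-5,7-bis(benzyloxy)-2-(4-methoxyphenyl)-4H-chromen-4-one F8. Stille coupling with tributyl(1-ethoxyvinyl)stannane (PdCl2(PPh3)2, dioxane, 90 °C) gives 3-[2,6-bis(benzyloxy)-3-(1-ethoxyvinyl)-4-hydroxyphenyl]-5,7-bis(benzyloxy)-2-(4-methoxyphenyl)-4H-chromen-4-one F9. Hydrolysis with 1 M HCl/THF (rt) then gives 15.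

**Further compounds**
F1 | step 6 | trans-3-[4-(allyloxy)-2,6-bis(benzyloxy)phenyl]-5,7-bis(benzyloxy)-2-(4-methoxyphenyl)chroman-4-one (racemic, one enantiomer drawn) | COc1ccc([C@H]2Oc3cc(OCc4ccccc4)cc(OCc4ccccc4)c3C(=O)[C@@H]2c2c(OCc3ccccc3)cc(OCC=C)cc2OCc2ccccc2)cc1
F2 | step 4 | 2-[4-(allyloxy)-2,6-bis(benzyloxy)phenyl]acetaldehyde | O=CCc1c(OCc2ccccc2)cc(OCC=C)cc1OCc1ccccc1
F3 | step 4 | 2-bromo-1,3,5-tris(benzyloxy)benzene | Brc1c(OCc2ccccc2)cc(OCc2ccccc2)cc1OCc1ccccc1
F4 | step 4 | [2,4,6-tris(benzyloxy)phenyl]lithium | [Li]c1c(OCc2ccccc2)cc(OCc2ccccc2)cc1OCc1ccccc1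
F5 | step 4 | 2-[4-(allyloxy)-2,6-bis(benzyloxy)phenyl]-1-[2,4,6-tris(benzyloxy)phenyl]ethanol (racemic) | OC(Cc1c(OCc2ccccc2)cc(OCC=C)cc1OCc1ccccc1)c1c(OCc2ccccc2)cc(OCc2ccccc2)cc1OCc1ccccc1
F6 | step 4 | 2-[4-(allyloxy)-2,6-bis(benzyloxy)phenyl]-1-[2,4,6-tris(benzyloxy)phenyl]ethanone | O=C(Cc1c(OCc2ccccc2)cc(OCC=C)cc1OCc1ccccc1)c1c(OCc2ccccc2)cc(OCc2ccccc2)cc1OCc1ccccc1
F7 | step 7 | 3-[2,6-bis(benzyloxy)-4-hydroxyphenyl]-5,7-bis(benzyloxy)-2-(4-methoxyphenyl)-4H-chromen-4-one | COc1ccc(-c2oc3cc(OCc4ccccc4)cc(OCc4ccccc4)c3c(=O)c2-c2c(OCc3ccccc3)cc(O)cc2OCc2ccccc2)cc1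
F8 | step 7 | 3-[2,6-bis(benzyloxy)-4-hydroxy-3-iodophenyl]-5,7-bis(benzyloxy)-2-(4-methoxyphenyl)-4H-chromen-4-one | COc1ccc(-c2oc3cc(OCc4ccccc4)cc(OCc4ccccc4)c3c(=O)c2-c2c(OCc3ccccc3)cc(O)c(I)c2OCc2ccccc2)cc1
F9 | step 7 | 3-[2,6-bis(benzyloxy)-3-(1-ethoxyvinyl)-4-hydroxyphenyl]-5,7-bis(benzyloxy)-2-(4-methoxyphenyl)-4H-chromen-4-one | COc1ccc(-c2oc3cc(OCc4ccccc4)cc(OCc4ccccc4)c3c(=O)c2-c2c(OCc3ccccc3)cc(O)c(C(=C)OCC)c2OCc2ccccc2)cc1
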